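Answer 4 questions with 2 runs in hand.

| flask | starting complex | incoming ligand | protic impurity | remark | time |
|---|---|---|---|---|---|
| eta | 0.024 M | 0.95 equiv | 2.4 mM | run made earlier |  |
| gamma | 0.036 M | 0.95 equiv | 2.4 mM | run made earlier |  |
| autumn | 0.024 M | 0.950 equiv (fed, over 12 min) | 2.40 mM | all else is in the flask from the start; the feed brings no volume worth counting | 20 min |
| dawn | 0.024 M | 0.950 equiv | 2.40 mM | everything together at the start | 20 min |
| spring | 0.024 M (fed, over 12 min) | 0.950 equiv | 2.40 mM | all else is in the flask from the start; the feed brings no volume worth counting | 20 min |

- eta (time / min: complex with two exchanged / %, starting complex / %): 1.50: 8, 66; 3.00: 13, 52; 5.00: 19, 45; 6.00: 20, 44; 8.00: 19, 41; 10.0: 17, 38; 12.0: 15, 36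
- gamma (time / min: complex with two exchanged / %, starting complex / %): 0.333: 1, 86; 1.00: 10, 68; 1.50: 13, 59; 2.50: 17, 51; 4.00: 20, 45; 5.00: 19, 43; 6.00: 16, 42

(readings scatter by 1.5 percentage points)

- the flask that comes out highest in amount of complex with two exchanged, in percent of the starting complex charged, or "all alike" when all lie within 1.5 percentage points (autumn / dawn / spring / all alike)
- complex with two exchanged at the end, in percent of the starting complex charged, autumn
- complex with two exchanged at the end, in percent of the starting complex charged, dawn
- complex with two exchanged at the end, in percent of the starting complex charged, spring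



Start from the fall after the peak. In the eta run, complex with two exchanged peaks at 20% at 6.00 min and stands at 15% at 12.0 min, so treat this as a pseudo-first-order loss of 0.0479 min⁻¹. Divide that by c(starting complex), 0.024 M, to get 0.0333 M⁻¹ s⁻¹. Dawn has the eta recipe, so carry the last eta reading through the remaining 8.00 min, which gives 10.2%. For the fed flasks, assume the same peak, reached when the feed stops at 12 min. That gives 13.6%, higher than dawn, and this reckoning does not part autumn from spring.

The weak link is that first rate, which rests on two readings 5 percentage points apart, each good to 1.5 points. Reforge it with the gamma run at 0.036 M: the fall from 20% at 4.00 min to 16% at 6.00 min gives 0.112 min⁻¹, or 0.0517 M⁻¹ s⁻¹ per unit of charge. Take the mean as the wear constant, the share of complex with two exchanged lost per second for each mole per litre of starting complex charged: 0.0425 M⁻¹ s⁻¹. Dawn moves to 9.20% and the fed flasks to 12.3%.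

The forecast gives 9% for autumn, 10% for dawn and 18% for spring, and says “Spring should be highest”. It parts from this reckoning by setting spring above autumn, where the reckoning holds them level.

The flasks end at 16.2% in autumn, 9.26% in dawn and 11.2% in spring.

    leaving ligand + complex with two exchanged → side product (k = 0.0680 M⁻¹ s⁻¹)
    protic impurity + starting complex → quenched substrate (k = 0.130 M⁻¹ s⁻¹)
    complex with one exchanged + incoming ligand → leaving ligand + complex with two exchanged (k = 0.370 M⁻¹ s⁻¹)
    starting complex + incoming ligand → leaving ligand + complex with one exchanged (k = 0.260 M⁻¹ s⁻¹)
    2 incoming ligand → self-condensation product (k = 0.0390 M⁻¹ s⁻¹)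

Strike out the reaction of leaving ligand with complex with two exchanged, and the lead of autumn over dawn shrinks from 7 points to 3.1 points. In autumn, the wear constant takes 6.7 points from the 17.2% standing when the feed stops, yet 16.2% remains, with 22.9% of the incoming ligand still there at that moment to make more. The neighbour with 0.096 M of starting complex wears at 0.245 min⁻¹, which keeps 14.1% over those same minutes, and it ends at 2.04%.

(All runs stem from a simulated flask with constants of no real substance; the scatter is artificial.)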